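## The problem

Bisnorstriatol 6 consists of two resorcinol rings joined through their C5 carbons by an unbranched, fully saturated tetradecane chain. It has no ring other than the two benzene rings and no stereocenter, so there is nothing to set and nothing that could direct a later step. Benzenes with 1,3-dioxygenation and a handle at C5 can be bought, so the real task is the fourteen-carbon tether and its two aryl–C(sp3) bonds. A saturated chain offers no group at which a carbon–carbon bond can be made, so the bond-forming reactivity has to come in as unsaturation that is erased afterwards, and the joining must not give mixtures of chain lengths. The four phenols are the fragile part: resorcinols are C-nucleophilic at C2, C4 and C6, bind copper and palladium, and are oxidatively coupled by the same CuCl/amine/O2 systems that join alkynes, so they must stay masked until the last step. The feature that opens the route is the symmetry of 6 about the midpoint of the C7–C8 bond of the chain. The two halves, each an aryl ring carrying seven chain carbons, are identical, so this bond can be made by dimerising one compound; if C7 and C8 are terminal alkyne carbons, the dimerisation is an oxidative homocoupling.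

## Retrosynthesis

**6 to 5.** The four phenolic O–H bonds of 6 are traced back to four O–CH3 bonds in 1,14-bis(3,5-dimethoxyphenyl)tetradecane 5. Methyl ethers are chosen because the aryl iodide 1 is sold with them in place and because they are inert to Pd(PPh3)2Cl2/CuI, to CuCl/TMEDA/O2 and to H2 over Pd/C. Benzyl ethers would fall during the hydrogenation and save a step, but the purchasable benzyl-protected aryl halide is a bromide that needs heat in the alkynylation, so that variant is held in reserve. The forward step only has to cleave four aryl methyl ethers on a molecule whose remainder is a saturated hydrocarbon.

**5 to 4.** No skeletal bond is cut here. Four triple bonds are written into the chain at C1, C6, C8 and C13, giving 1,14-bis(3,5-dimethoxyphenyl)tetradeca-1,6,8,13-tetrayne 4. This turns an inert chain into one whose C7–C8 bond is the retron of an alkyne–alkyne coupling and whose aryl–C1 bonds are retrons of an aryl–alkyne coupling. The forward reaction is exhaustive hydrogenation over Pd/C, which has to leave the arenes and aryl ethers alone; no benzylic heteroatom is present to be hydrogenolysed.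

**4 to 3 + 3.** The sp–sp bond C7–C8 of 4 is cut, giving two molecules of 1-(hepta-1,6-diyn-1-yl)-3,5-dimethoxybenzene 3. Cutting both aryl–C1 bonds first would need an α,ω-diyne spanning the whole tether, which cannot be bought. Cutting sp–sp3 bonds would need two stoichiometric acetylide alkylations on a long dihalide. The midpoint cut halves the molecule exactly (fifteen carbons instead of thirty), uses a single substrate, and needs only catalytic CuCl and oxygen. The forward reaction must engage the terminal alkyne only and leave the internal aryl alkyne and the arene untouched.

**3 to 1 + 2.** The aryl–C(sp) bond of 3 is cut, giving 1-iodo-3,5-dimethoxybenzene 1 and hepta-1,6-diyne 2, both commercial. A Sonogashira coupling makes this bond at room temperature from the iodide. The demand on the forward step is mono-arylation of a diyne with two equivalent ends. This is handled by an excess of the volatile, recoverable 2, and by exclusion of oxygen so that alkyne homocoupling is kept for the next step.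

## Roads not taken

Alternative 1: Both benzene rings are taken apart, each into a four-carbon cyclobutenone and a two-carbon ynol ether. The precursors are 3,3'-(tetradecane-1,14-diyl)bis(cyclobut-2-en-1-one) A1 and ethoxyacetylene A2.
- Forward key step: heating A1 with A2 would start a pericyclic cascade at each end. The cyclobutenone opens to a vinylketene, adds the ynol ether in a [2+2] sense, the new vinylcyclobutenone opens, and the dienylketene closes by 6π electrocyclisation and tautomerises. The product of this key step is 5,5'-(tetradecane-1,14-diyl)bis(3-ethoxyphenol) A3. De-ethylation of A3 would give 6.
- Merits: the tether is saturated from the start, so there is no hydrogenation and no statistical step. The 1,3,5-pattern of A3 is fixed by the polarity of A2. The two oxygens of each ring come out differentiated.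
- Weak points: it builds two rings that can be bought ready-made as 1. A1 is not an article of commerce. It would come from octadeca-1,17-diyne A4 by twofold [2+2] cycloaddition of a dihaloketene and reductive dehalogenation, and A4 itself must be made. Two four-stage cascades must both finish in one molecule. A2 is volatile and costly. The oxygen differentiation in A3 is useless for a target with four identical phenols, and a dealkylation is still needed.
- Comparison: at least five operations against four, through sensitive intermediates. It would be the better road for an analogue whose ring substitution cannot be bought. The chosen plan sets against this that for 6 the arene is commercial and only the chain has to be made.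

Alternative 2: The two aryl–C(sp3) bonds are cut. The ring is made nucleophilic at its ipso carbon by dissolving-metal reduction of 3,5-dimethoxybenzoic acid A5, and the whole chain is bought as 1,14-dibromotetradecane A6.
- Forward key step: lithium in liquid ammonia would reduce two molecules of A5 to dienolate dianions, which alkylate at C1 with the two ends of A6. The product of this key step is 1,1'-(tetradecane-1,14-diyl)bis(3,5-dimethoxycyclohexa-2,5-diene-1-carboxylic acid) A7. Oxidative decarboxylation of A7 would rearomatise both rings to 5, where this road joins the chosen one.
- Merits: A5 and A6 are the cheapest materials of all routes, the chain is bought intact, no palladium or copper is used, there is no hydrogenation, and 6 is reached in three steps, one fewer than the chosen plan.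
- Weak points: two stoichiometric alkylations must both occur on one lipophilic dihalide, and A6 dissolves poorly in ammonia at low temperature. Mono-alkylation, elimination and reduction of the C–Br bond by dissolved lithium would give chain-terminated by-products of similar polarity. A7 is an acid-sensitive bis(enol ether) diacid. The carboxyl groups of A7 are lost again in a step that needs a stoichiometric oxidant.
- Comparison: shorter by a step and cheaper, which is a real advantage. The chosen plan sets against it that its bond-forming steps are catalytic and run at ambient temperature, that its only statistical event uses a volatile reagent in excess, and that 3, 4 and 5 are neutral compounds that are simple to purify. Both roads end with the same demethylation.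

Alternative 3: In each ring the bond between the ester-bearing carbon and the chain-bearing carbon is cut, which unrolls both arenes into a linear polyketide. The precursor is dimethyl 3,5,7,22,24,26-hexaoxooctacosanedioate A10. It would be reached by twofold acylation of the polyanion of methyl 3,5-dioxohexanoate A9 with dimethyl hexadecanedioate A8.
- Forward key step: in aqueous base each 3,5,7-triketo ester terminus of A10 would close by aldol attack of C2 on the C7 ketone, then dehydrate and enolise. The product of this key step is dimethyl 6,6'-(tetradecane-1,14-diyl)bis(2,4-dihydroxybenzoate) A11. Saponification and decarboxylation of A11 would give 6.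
- Merits: no protecting group is used at all, since the phenols of A11 are created by the ring-forming step. A8 and A9 are cheap, and the step count is about the same as in the chosen plan.
- Weak points: the twofold acylation of A8 by the polyanion of A9 is stoichiometric in strong base, and a chain acylated at one end only is hard to remove. A10 is a mixture of enol tautomers that resists purification. Each terminus of A10 can close in three ways (the wanted aldol closure, a Claisen-type C-acylation, or lactonisation through an enol oxygen), and the wanted mode must win twice in one molecule. An ester hydrolysis and a decarboxylation still follow from A11.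
- Comparison: it wins on protecting-group economy and avoids transition metals. The chosen plan pays for its methyl ethers with one deprotection step, and sets against that a single, predictable event in each step.

Key step: step 2

Remark on the chemistry: the target has no stereogenic element, so no step sets or endangers a stereocenter and all SMILES are given without stereodescriptors.

## Route

Step 1
Reactants: 1 1-iodo-3,5-dimethoxybenzene; 2 hepta-1,6-diyne
Product: 3 1-(hepta-1,6-diyn-1-yl)-3,5-dimethoxybenzene
Conditions: Pd(PPh3)2Cl2 (2 mol%), CuI (4 mol%), Et3N, THF, rt, argon; 2 (5 equiv), slow addition of 1
Reagents that add atoms: none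
Why: Sonogashira coupling; the aryl iodide adds oxidatively to zerovalent palladium at room temperature, the copper acetylide of 2 transmetalates and reductive elimination forms the aryl–alkyne bond. A fivefold excess of the volatile diyne and slow addition of 1 should hold the statistical second arylation down, and exclusion of oxygen suppresses alkyne homocoupling.

Step 2
Reactants: 3 1-(hepta-1,6-diyn-1-yl)-3,5-dimethoxybenzene (two molecules)
Product: 4 1,14-bis(3,5-dimethoxyphenyl)tetradeca-1,6,8,13-tetrayne
Conditions: CuCl (10 mol%), TMEDA (20 mol%), O2 (1 atm), acetone, rt
Reagents that add atoms: none
Why: Glaser–Hay oxidative homocoupling of a terminal alkyne, the closest known reaction type and a direct application of it. TMEDA-ligated CuCl π-complexes the terminal triple bond of 3, which acidifies its C–H bond so that the amine removes the proton and a monovalent copper acetylide forms. Dioxygen oxidises the copper, and a dinuclear bis(acetylide) at the higher oxidation level collapses by reductive elimination to the sp–sp bond between C7 and C8, returning monovalent copper that oxygen reoxidises, with water as the only co-product. Both carbons joined are nucleophilic acetylide carbons, and the oxidant supplies the polarity inversion. No ring closes and no stereocenter is created, so no mode of closure and no controlling element are involved. The selectivity needed is for the terminal over the internal aryl alkyne, and the substrate secures it, because only the terminal alkyne has the C–H bond through which a copper acetylide can form. A single substrate dimerises, so no homo- versus cross-coupling question arises. The methyl ethers keep the arene rings inert to CuCl/TMEDA/O2, which would oxidatively couple free resorcinols.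

Step 3
Reactants: 4 1,14-bis(3,5-dimethoxyphenyl)tetradeca-1,6,8,13-tetrayne
Product: 5 1,14-bis(3,5-dimethoxyphenyl)tetradecane
Conditions: H2 (1–3 atm), 10% Pd/C, EtOAc/EtOH, rt
Reagents that add atoms: none
Why: Heterogeneous catalytic hydrogenation; the two aryl alkynes and the central 1,3-diyne should take up eight equivalents of hydrogen through alkene intermediates that Pd/C also reduces readily. The arene rings and aryl methyl ethers are inert under these conditions and there is no benzylic C–O bond to hydrogenolyse.

Step 4
Reactants: 5 1,14-bis(3,5-dimethoxyphenyl)tetradecane
Product: 6 bisnorstriatol, 5,5'-(tetradecane-1,14-diyl)bis(benzene-1,3-diol)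
Conditions: BBr3 (8 equiv), CH2Cl2, −78 °C to rt; then H2O, 0 °C
Reagents that add atoms: none
Why: Lewis acid-mediated cleavage of aryl methyl ethers with BBr3; boron coordinates each ether oxygen, bromide attacks the methyl carbon in an SN2 step, and hydrolysis of the aryl borates on work-up frees the four phenols. The rest of the molecule is a saturated hydrocarbon chain with nothing else to react.

## Compound list

1 | 1-iodo-3,5-dimethoxybenzene | COc1cc(I)cc(OC)c1 | starting material
2 | hepta-1,6-diyne | C#CCCCC#C | starting material
3 | 1-(hepta-1,6-diyn-1-yl)-3,5-dimethoxybenzene | COc1cc(OC)cc(C#CCCCC#C)c1 | intermediate
4 | 1,14-bis(3,5-dimethoxyphenyl)tetradeca-1,6,8,13-tetrayne | COc1cc(OC)cc(C#CCCCC#CC#CCCCC#Cc2cc(OC)cc(OC)c2)c1 | intermediate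
5 | 1,14-bis(3,5-dimethoxyphenyl)tetradecane | COc1cc(OC)cc(CCCCCCCCCCCCCCc2cc(OC)cc(OC)c2)c1 | intermediate
6 | bisnorstriatol, 5,5'-(tetradecane-1,14-diyl)bis(benzene-1,3-diol) | Oc1cc(O)cc(CCCCCCCCCCCCCCc2cc(O)cc(O)c2)c1 | target

Total step count: 4. Longest linear sequence: 4 steps (1 to 3 to 4 to 5 to 6).

## Least certain steps

Risk at step 2 (the key step). The most likely failure is stalling of the copper turnover together with oligomerisation or decomposition of the conjugated diyne during long exposure to oxygen, amine and light, so that material is lost on isolation. The fallback forms the same C7–C8 bond without oxygen. Starting from 3, one half of the material would be brominated at the terminal alkyne carbon (NBS, 1.05 equiv, catalytic AgNO3, acetone, rt, short reaction time) to 1-(7-bromohepta-1,6-diyn-1-yl)-3,5-dimethoxybenzene F1. The silver acetylide pathway should be much faster than bromination of the electron-rich ring. F1 would then be joined to a second equivalent of 3 by Cadiot–Chodkiewicz coupling (CuCl, NH2OH·HCl, n-BuNH2, MeOH/THF, 0 °C), which returns to the route at 4.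

Risk at step 1. The two alkyne ends of 2 are equivalent, so the risk is arylation of the remaining terminus of the product, along with premature oxidative dimerisation of the diyne if oxygen leaks in. Both processes consume 1 and complicate the separation. The fallback removes the statistical element. Starting from 1, Sonogashira coupling with 5-chloropent-1-yne (1.2 equiv; Pd(PPh3)2Cl2, CuI, Et3N, THF, rt), which has only one alkyne, would give 1-(5-chloropent-1-yn-1-yl)-3,5-dimethoxybenzene F2. Displacement of the primary chloride of F2 with lithium acetylide–ethylenediamine complex (LiC≡CH·H2NCH2CH2NH2, DMSO, catalytic NaI, rt) would install the terminal alkyne and return to the route at 3.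

Risk at step 4. Four ether cleavages must all go to completion. Partial demethylation would leave closely related phenol ethers that are hard to separate from the amphiphilic product, and it would be made worse if partly cleaved boron-bound intermediates precipitate from dichloromethane. The fallback changes the protecting group so that no separate deprotection exists. Starting from 2, Sonogashira coupling with purchased 1,3-bis(benzyloxy)-5-bromobenzene (Pd(PPh3)2Cl2, CuI, Et3N, 60 °C) would give 1,3-bis(benzyloxy)-5-(hepta-1,6-diyn-1-yl)benzene F3. Glaser–Hay coupling of F3 as in step 2 would give 1,14-bis[3,5-bis(benzyloxy)phenyl]tetradeca-1,6,8,13-tetrayne F4. Hydrogenation of F4 over 10% Pd/C (H2, THF/MeOH, rt) would saturate the chain and hydrogenolyse the four benzyl ethers in the same operation, returning to the route at 6.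

## Further compounds

F1 | step 2 | 1-(7-bromohepta-1,6-diyn-1-yl)-3,5-dimethoxybenzene | COc1cc(OC)cc(C#CCCCC#CBr)c1
F2 | step 1 | 1-(5-chloropent-1-yn-1-yl)-3,5-dimethoxybenzene | COc1cc(OC)cc(C#CCCCCl)c1
F3 | step 4 | 1,3-bis(benzyloxy)-5-(hepta-1,6-diyn-1-yl)benzene | C#CCCCC#Cc1cc(OCc2ccccc2)cc(OCc2ccccc2)c1
F4 | step 4 | 1,14-bis[3,5-bis(benzyloxy)phenyl]tetradeca-1,6,8,13-tetrayne | c1ccccc1COc1cc(OCc2ccccc2)cc(C#CCCCC#CC#CCCCC#Cc2cc(OCc3ccccc3)cc(OCc3ccccc3)c2)c1
A1 | alternative 1 | 3,3'-(tetradecane-1,14-diyl)bis(cyclobut-2-en-1-one) | O=C1C=C(CCCCCCCCCCCCCCC2=CC(=O)C2)C1
A2 | alternative 1 | ethoxyacetylene | CCOC#C
A3 | alternative 1 | 5,5'-(tetradecane-1,14-diyl)bis(3-ethoxyphenol) | CCOc1cc(O)cc(CCCCCCCCCCCCCCc2cc(O)cc(OCC)c2)c1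
A4 | alternative 1 | octadeca-1,17-diyne | C#CCCCCCCCCCCCCCCC#C
A5 | alternative 2 | 3,5-dimethoxybenzoic acid | COc1cc(OC)cc(C(=O)O)c1
A6 | alternative 2 | 1,14-dibromotetradecane | BrCCCCCCCCCCCCCCBr
A7 | alternative 2 | 1,1'-(tetradecane-1,14-diyl)bis(3,5-dimethoxycyclohexa-2,5-diene-1-carboxylic acid) | OC(=O)C1(CCCCCCCCCCCCCCC2(C(=O)O)C=C(OC)CC(OC)=C2)C=C(OC)CC(OC)=C1
A8 | alternative 3 | dimethyl hexadecanedioate | COC(=O)CCCCCCCCCCCCCCC(=O)OC
A9 | alternative 3 | methyl 3,5-dioxohexanoate | COC(=O)CC(=O)CC(C)=O
A10 | alternative 3 | dimethyl 3,5,7,22,24,26-hexaoxooctacosanedioate | COC(=O)CC(=O)CC(=O)CC(=O)CCCCCCCCCCCCCCC(=O)CC(=O)CC(=O)CC(=O)OC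
A11 | alternative 3 | dimethyl 6,6'-(tetradecane-1,14-diyl)bis(2,4-dihydroxybenzoate) | COC(=O)c1c(O)cc(O)cc1CCCCCCCCCCCCCCc1cc(O)cc(O)c1C(=O)OC
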